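**Retrosynthetic overview**
1. The target is an achiral diaryl ether of ring A (2,4-dihydroxy-6-pentylphenoxy) and ring B (benzoic acid ring: C1 CO2H, C2 O-aryl, C4 OMe, C6 pentanoyl).
2. The strategy rests on ring B carrying the ether oxygen (on C2) and the carboxyl carbon (on C1) on adjacent ring carbons, with the ketone-bearing C6 next to C1; C1 and C2 are treated as the two ends of an aryne triple bond.
3. Key disconnection: O–C2 and C1–CO2H are cut together, giving the ring A phenoxide, the C1–C2 aryne of ring B (from an ortho-silyl aryl triflate with the ketone held as a dioxolane) and CO2.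
4. The ring A phenol comes from olivetol (formylation, benzylation, Dakin oxidation); the ring B silyl triflate comes from 4-methoxyphenol and pentanoyl chloride (Fries, bromination, silylation, ketalization, retro-Brook/triflation).
5. Neither benzene ring is built; the only ring formed is the protecting dioxolane (step 7), opened again in step 11 after debenzylation.

Key step: step 9

Remark: the target has no stereocenter and is drawn and made as the open keto acid, which may equilibrate with its cyclic lactol (3-butyl-3-hydroxyphthalide) form.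

**Route**

Step 1
Reactants: 1 olivetol (5-pentylbenzene-1,3-diol)
Product: 3 2,4-dihydroxy-6-pentylbenzaldehyde, via iminium chloride 2 (not isolated)
Conditions: POCl3, DMF, 0 °C to rt; then H2O, 50 °C
Reagents that add atoms: N,N-dimethylformamide, CN(C)C=O; water, O
Why: Vilsmeier–Haack formylation of a 5-alkylresorcinol should enter at C4 (para to one hydroxyl, ortho to the other), as it does with orcinol, and hydrolysis of the iminium salt gives the aldehyde.

Step 2
Reactants: 3 2,4-dihydroxy-6-pentylbenzaldehyde
Product: 4 2,4-bis(benzyloxy)-6-pentylbenzaldehyde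
Conditions: BnBr (2.5 equiv), K2CO3, DMF, 60 °C
Reagents that add atoms: benzyl bromide, BrCc1ccccc1
Why: Williamson etherification with excess benzyl bromide and carbonate in DMF should alkylate both phenols, including the hydrogen-bonded one next to the formyl group.

Step 3
Reactants: 4 2,4-bis(benzyloxy)-6-pentylbenzaldehyde
Product: 6 2,4-bis(benzyloxy)-6-pentylphenol, via aryl formate 5 (not isolated)
Conditions: mCPBA, CH2Cl2, 0 °C to rt; aq. Na2S2O3/NaHCO3 wash; then K2CO3 (cat.), MeOH, rt
Reagents that add atoms: 3-chloroperoxybenzoic acid, OOC(=O)c1cccc(Cl)c1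
Why: In this Dakin-type Baeyer–Villiger oxidation the electron-rich aryl group migrates to give the aryl formate, which mild methanolysis converts into the phenol without touching the benzyl ethers.

Step 4
Reactants: 7 4-methoxyphenol; 8 pentanoyl chloride
Product: 10 1-(2-hydroxy-5-methoxyphenyl)pentan-1-one, via 4-methoxyphenyl pentanoate 9 (not isolated)
Conditions: neat, 80 °C; then TiCl4, 120 °C; aq. HCl work-up
Reagents that add atoms: none
Why: O-acylation followed by a TiCl4-promoted Fries rearrangement must place the acyl group ortho to the phenol because the para position carries the methoxy group, and the chelated ortho-hydroxy ketone is the thermodynamic sink.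

Step 5
Reactants: 10 1-(2-hydroxy-5-methoxyphenyl)pentan-1-one
Product: 11 1-(3-bromo-2-hydroxy-5-methoxyphenyl)pentan-1-one
Conditions: NBS (1.0 equiv), i-Pr2NH (cat.), CH2Cl2, 0 °C to rt, dark
Reagents that add atoms: N-bromosuccinimide, O=C1CCC(=O)N1Br
Why: Amine-catalysed electrophilic bromination of a phenol should go to the only free position ortho to the hydroxyl, which is also meta to the deactivating acyl group, and these non-acidic, non-radical conditions should spare the ketone alpha position.

Step 6
Reactants: 11 1-(3-bromo-2-hydroxy-5-methoxyphenyl)pentan-1-one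
Product: 12 1-[3-bromo-5-methoxy-2-(trimethylsilyloxy)phenyl]pentan-1-one
Conditions: (Me3Si)2NH, TMSCl (cat.), THF, 65 °C; concentrate, use crude
Reagents that add atoms: hexamethyldisilazane, C[Si](C)(C)N[Si](C)(C)C
Why: O-silylation of the phenol with hexamethyldisilazane places the silicon that will later migrate to carbon and removes the hydrogen bond that deactivates the ketone toward ketalization.

Step 7
Reactants: 12 1-[3-bromo-5-methoxy-2-(trimethylsilyloxy)phenyl]pentan-1-one
Product: 13 2-[3-bromo-5-methoxy-2-(trimethylsilyloxy)phenyl]-2-butyl-1,3-dioxolane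
Conditions: Me3SiOCH2CH2OSiMe3, TMSOTf (cat.), CH2Cl2, −78 °C to rt; pyridine quench, non-aqueous work-up, use crude
Reagents that add atoms: 1,2-bis(trimethylsilyloxy)ethane, C[Si](C)(C)OCCO[Si](C)(C)C
Why: Noyori ketalization is aprotic and driven by formation of hexamethyldisiloxane, so the aryl ketone should be converted into the dioxolane while the labile aryl silyl ether stays in place.

Step 8
Reactants: 13 2-[3-bromo-5-methoxy-2-(trimethylsilyloxy)phenyl]-2-butyl-1,3-dioxolane
Product: 15 2-(2-butyl-1,3-dioxolan-2-yl)-4-methoxy-6-(trimethylsilyl)phenyl trifluoromethanesulfonate, via lithium phenoxide 14 (not isolated)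
Conditions: n-BuLi (1.05 equiv), THF, −78 °C; then Tf2O, −78 to 0 °C; aq. NaHCO3
Reagents that add atoms: trifluoromethanesulfonic anhydride, O=S(=O)(OS(=O)(=O)C(F)(F)F)C(F)(F)F
Why: Bromine–lithium exchange triggers the 1,3 O-to-C silyl shift (retro-Brook rearrangement) and the resulting lithium phenoxide is triflated in the same flask; the ketal has no carbonyl or acidic proton for butyllithium to attack.

Step 9
Reactants: 6 2,4-bis(benzyloxy)-6-pentylphenol; 15 2-(2-butyl-1,3-dioxolan-2-yl)-4-methoxy-6-(trimethylsilyl)phenyl trifluoromethanesulfonate; 16 carbon dioxide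
Product: 19 2-[2,4-bis(benzyloxy)-6-pentylphenoxy]-6-(2-butyl-1,3-dioxolan-2-yl)-4-methoxybenzoic acid, via potassium phenoxide 17 (not isolated), via aryne 18 (not isolated)
Conditions: 6 (1.3 equiv), KH, THF, 0 °C; then 18-crown-6, CsF, CO2 (1 atm), 15 added slowly, THF, 0 °C to rt; cold 0.5 M HCl to pH 4
Reagents that add atoms: none
Why: Proposed new method: fluoride from CsF attacks the silicon of 15 and triflate leaves, giving aryne 18 with the triple bond between C1 and C2 of ring B; the preformed potassium phenoxide 17 adds through oxygen at C2, and the resulting C1 aryl anion, flanked by the new aryloxy group and the ketal carbon, adds to CO2 to give the carboxylate that acid work-up converts into 19. The closest known reaction type is the three-component coupling of arynes with amines and CO2 to anthranilic acids, taken together with fluoride-mediated O-arylation of hindered phenols by arynes; a phenoxide has not been shown as the nucleophile in the CO2 coupling. No ring is closed and no stereocenter is formed; the step makes only the O–C2 and C1–CO2H bonds. Attack at C2 and not C1 should follow from the C6 substituent, whose quaternary ketal carbon shields C1 and, being inductively withdrawing, polarizes the aryne so that negative charge develops next to it, while the C4 methoxy group is too remote to matter much. Carboxylation and not protonation of the C1 anion rests on the aprotic medium (KH leaves no O–H, THF replaces acetonitrile, CO2 is in excess), and ring A can arylate only on oxygen because both ortho positions and the para position are substituted. The free phenoxide is expected to outrun its reversibly formed carbonate in adding to the aryne, which is the point that remains to be shown.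

Step 10
Reactants: 19 2-[2,4-bis(benzyloxy)-6-pentylphenoxy]-6-(2-butyl-1,3-dioxolan-2-yl)-4-methoxybenzoic acid
Product: 20 2-(2-butyl-1,3-dioxolan-2-yl)-6-(2,4-dihydroxy-6-pentylphenoxy)-4-methoxybenzoic acid
Conditions: H2 (1 atm), 10% Pd/C, EtOAc, rt
Reagents that add atoms: none
Why: Hydrogenolysis of the two benzyl ethers over Pd/C should leave the diaryl ether, the methyl ether and the acid untouched, and the ketone stays masked so that no aryl carbonyl is exposed to hydrogen.

Step 11
Reactants: 20 2-(2-butyl-1,3-dioxolan-2-yl)-6-(2,4-dihydroxy-6-pentylphenoxy)-4-methoxybenzoic acid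
Product: 21 2-(2,4-dihydroxy-6-pentylphenoxy)-4-methoxy-6-pentanoylbenzoic acid (CNP0189595.0)
Conditions: 1 M HCl, THF, rt, under argon
Reagents that add atoms: water, O
Why: Acid-catalysed hydrolysis of the aryl dioxolane, assisted by the neighbouring carboxyl group, releases the ketone; any pseudo-ester formed from the ketal and the acid in step 10 hydrolyses to the same keto acid.

**Compound list**
1 | olivetol (5-pentylbenzene-1,3-diol) | CCCCCc1cc(O)cc(O)c1 | starting material
2 | [(2,4-dihydroxy-6-pentylphenyl)methylidene]dimethyliminium chloride | CCCCCc1cc(O)cc(O)c1C=[N+](C)C.[Cl-] | intermediate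
3 | 2,4-dihydroxy-6-pentylbenzaldehyde | CCCCCc1cc(O)cc(O)c1C=O | intermediate
4 | 2,4-bis(benzyloxy)-6-pentylbenzaldehyde | CCCCCc1cc(OCc2ccccc2)cc(OCc2ccccc2)c1C=O | intermediate
5 | 2,4-bis(benzyloxy)-6-pentylphenyl formate | CCCCCc1cc(OCc2ccccc2)cc(OCc2ccccc2)c1OC=O | intermediate
6 | 2,4-bis(benzyloxy)-6-pentylphenol | CCCCCc1cc(OCc2ccccc2)cc(OCc2ccccc2)c1O | intermediate
7 | 4-methoxyphenol | COc1ccc(O)cc1 | starting material
8 | pentanoyl chloride | CCCCC(Cl)=O | starting material
9 | 4-methoxyphenyl pentanoate | CCCCC(=O)Oc1ccc(OC)cc1 | intermediate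
10 | 1-(2-hydroxy-5-methoxyphenyl)pentan-1-one | CCCCC(=O)c1cc(OC)ccc1O | intermediate
11 | 1-(3-bromo-2-hydroxy-5-methoxyphenyl)pentan-1-one | CCCCC(=O)c1cc(OC)cc(Br)c1O | intermediate
12 | 1-[3-bromo-5-methoxy-2-(trimethylsilyloxy)phenyl]pentan-1-one | CCCCC(=O)c1cc(OC)cc(Br)c1O[Si](C)(C)C | intermediate
13 | 2-[3-bromo-5-methoxy-2-(trimethylsilyloxy)phenyl]-2-butyl-1,3-dioxolane | CCCCC1(OCCO1)c2cc(OC)cc(Br)c2O[Si](C)(C)C | intermediate
14 | lithium 2-(2-butyl-1,3-dioxolan-2-yl)-4-methoxy-6-(trimethylsilyl)phenoxide | CCCCC1(OCCO1)c2cc(OC)cc([Si](C)(C)C)c2[O-].[Li+] | intermediate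
15 | 2-(2-butyl-1,3-dioxolan-2-yl)-4-methoxy-6-(trimethylsilyl)phenyl trifluoromethanesulfonate | CCCCC1(OCCO1)c2cc(OC)cc([Si](C)(C)C)c2OS(=O)(=O)C(F)(F)F | intermediate
16 | carbon dioxide | O=C=O | starting material
17 | potassium 2,4-bis(benzyloxy)-6-pentylphenoxide | CCCCCc1cc(OCc2ccccc2)cc(OCc2ccccc2)c1[O-].[K+] | intermediate
18 | 3-(2-butyl-1,3-dioxolan-2-yl)-5-methoxy-1,2-didehydrobenzene (aryne, triple bond between C1 and C2 of ring B) | CCCCC1(OCCO1)C2=CC(OC)=CC#C2 | intermediate
19 | 2-[2,4-bis(benzyloxy)-6-pentylphenoxy]-6-(2-butyl-1,3-dioxolan-2-yl)-4-methoxybenzoic acid | CCCCCc1cc(OCc2ccccc2)cc(OCc2ccccc2)c1Oc3cc(OC)cc(C4(CCCC)OCCO4)c3C(=O)O | intermediate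
20 | 2-(2-butyl-1,3-dioxolan-2-yl)-6-(2,4-dihydroxy-6-pentylphenoxy)-4-methoxybenzoic acid | CCCCCc1cc(O)cc(O)c1Oc2cc(OC)cc(C3(CCCC)OCCO3)c2C(=O)O | intermediate
21 | 2-(2,4-dihydroxy-6-pentylphenoxy)-4-methoxy-6-pentanoylbenzoic acid | CCCCCc1cc(O)cc(O)c1Oc1cc(OC)cc(C(=O)CCCC)c1C(=O)O | target

**Step count**
Total: 11 steps. Longest linear sequence: 8 steps (steps 4 to 11, from 4-methoxyphenol); the ring A branch is 3 steps (steps 1 to 3) before the coupling.

**Steps most likely to fail**

Step 9 (three-component aryne coupling). Three processes could defeat it: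
- the phenoxide may be tied up as its carbonate under CO2, and that carbonate may add to the aryne through oxygen with acyl transfer;
- the C1 aryl anion may be protonated (from solvent, benzylic C–H or adventitious water) before it meets CO2;
- the phenoxide may add at C1 instead of C2.

The fallback uses known chemistry only, sets out from phenol 6 and returns at acid 19. Ring B is rebuilt with the carboxyl carbon already on C1 as an aldehyde that activates a neighbouring fluoride. Commercial 3-fluoro-5-methoxybenzonitrile is treated with n-BuMgBr and then aqueous acid to give 1-(3-fluoro-5-methoxyphenyl)pentan-1-one F1. NBS in MeCN should brominate para to the methoxy group to give 1-(2-bromo-3-fluoro-5-methoxyphenyl)pentan-1-one F2. Ethylene glycol with TsOH under Dean–Stark conditions gives 2-(2-bromo-3-fluoro-5-methoxyphenyl)-2-butyl-1,3-dioxolane F3. Bromine–lithium exchange (n-BuLi, THF, −78 °C) and a DMF quench give 2-(2-butyl-1,3-dioxolan-2-yl)-6-fluoro-4-methoxybenzaldehyde F4. Nucleophilic aromatic substitution of the fluoride ortho to the formyl group by phenol 6 (K2CO3, DMF, 100 °C) gives 2-[2,4-bis(benzyloxy)-6-pentylphenoxy]-6-(2-butyl-1,3-dioxolan-2-yl)-4-methoxybenzaldehyde F5. Pinnick oxidation (NaClO2, NaH2PO4, 2-methyl-2-butene, t-BuOH/H2O) then delivers 19.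

Step 7 (ketalization of the silylated aryl ketone). The aryl silyl ether may be lost or scrambled under silyl triflate catalysis or on work-up, and the ortho-substituted aryl ketone may convert incompletely. The fallback sets out from bromophenol 11 and returns at 13, bypassing 12; it reverses the order and changes the kind of ketalization. Phenol 11 is ketalized under Brønsted-acid, water-removing conditions (ethylene glycol, HC(OEt)3, TsOH cat., toluene, Dean–Stark) to give 2-bromo-6-(2-butyl-1,3-dioxolan-2-yl)-4-methoxyphenol F6. F6 is a phenol that can be purified, and it is then silylated with hexamethyldisilazane to give 13.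

Step 10 (hydrogenolytic debenzylation). The benzylic C–O bonds of the ketal may be hydrogenolysed once the neighbouring acid opens it to a pseudo-ester, or debenzylation may stall on the hindered, acidic substrate. The fallback sets out from 19 and returns at target 21, replacing hydrogenation with Lewis-acid debenzylation after the ketone is unmasked. Mild aqueous acid (1 M HCl, THF) first gives 2-[2,4-bis(benzyloxy)-6-pentylphenoxy]-4-methoxy-6-pentanoylbenzoic acid F7. BCl3 with pentamethylbenzene as cation scavenger (CH2Cl2, −78 °C) then cleaves both benzyl ethers, sparing the methyl ether and the diaryl ether, to give 21; step 11 is not needed.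

**Further compounds**
F1 | step 9 | 1-(3-fluoro-5-methoxyphenyl)pentan-1-one | CCCCC(=O)c1cc(F)cc(OC)c1
F2 | step 9 | 1-(2-bromo-3-fluoro-5-methoxyphenyl)pentan-1-one | CCCCC(=O)c1cc(OC)cc(F)c1Br
F3 | step 9 | 2-(2-bromo-3-fluoro-5-methoxyphenyl)-2-butyl-1,3-dioxolane | CCCCC1(OCCO1)c2cc(OC)cc(F)c2Br
F4 | step 9 | 2-(2-butyl-1,3-dioxolan-2-yl)-6-fluoro-4-methoxybenzaldehyde | CCCCC1(OCCO1)c2cc(OC)cc(F)c2C=O
F5 | step 9 | 2-[2,4-bis(benzyloxy)-6-pentylphenoxy]-6-(2-butyl-1,3-dioxolan-2-yl)-4-methoxybenzaldehyde | CCCCCc1cc(OCc2ccccc2)cc(OCc2ccccc2)c1Oc3cc(OC)cc(C4(CCCC)OCCO4)c3C=O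
F6 | step 7 | 2-bromo-6-(2-butyl-1,3-dioxolan-2-yl)-4-methoxyphenol | CCCCC1(OCCO1)c2cc(OC)cc(Br)c2O
F7 | step 10 | 2-[2,4-bis(benzyloxy)-6-pentylphenoxy]-4-methoxy-6-pentanoylbenzoic acid | CCCCCc1cc(OCc2ccccc2)cc(OCc2ccccc2)c1Oc3cc(OC)cc(C(=O)CCCC)c3C(=O)O
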